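Assumption: the SMILES is read as the (1S,2S,4S,11S) isomer, with serrulatane-style atom labels used throughout (C1 methyl, C2 acetoxy, C4 side chain, C6 acetoxymethyl, C8 hydroxyl, C11 side-chain stereocentre); C1-methyl is trans to C2-O and C2-O is cis to the C4 chain.

**Retrosynthetic overview**
1. Target ⇐ tetralin triol, by peracetylation and selective cleavage of the phenolic acetate.
2. C2–O bond (with C1–H) ⇐ the C1=C2 alkene of an 8-acetoxy-1-methyl-3,4-dihydronaphthalene, by acetate-directed asymmetric hydroboration–oxidation; this step sets C1 and C2.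
3. Ring B (the only ring made; aromatic ring A is bought) ⇐ phenoxide-templated cyclodehydration of a 5-aryl-2-pentanone (C1–C8a bond).
4. That ketone ⇐ γ-aryl enone ⇐ Wittig trapping of the α-aryl aldehyde from (S)-citronellal and an aryl(mesityl)iodonium salt (C4–aryl bond; C4 by organocatalysis, C11 from the chiral pool).
5. Iodonium salt ⇐ methyl 3-hydroxy-5-iodobenzoate.

**Route**

Step 1
Reactants: 1 methyl 3-hydroxy-5-iodobenzoate
Product: 3 [3-(acetyloxy)-5-iodophenyl]methyl acetate, via iodo diol 2 (not isolated)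
Conditions: i-Bu2AlH (3.5 equiv), THF, −78 → 0 °C; aq. KNaC4H4O6 work-up; crude: Ac2O, pyridine, DMAP (cat.), CH2Cl2, 23 °C
Reagents that add atoms: acetic anhydride CC(=O)OC(C)=O
Why: Aluminium hydride reduction of the ester to the benzylic alcohol followed by acetylation of both hydroxyls (nucleophilic acyl substitution), which masks them for the acidic, oxidising iodonium synthesis; no stereocentre is involved.

Step 2
Reactants: 3 [3-(acetyloxy)-5-iodophenyl]methyl acetate
Product: 4 [3-(acetyloxy)-5-(acetyloxymethyl)phenyl](2,4,6-trimethylphenyl)iodonium trifluoromethanesulfonate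
Conditions: mCPBA (1.1 equiv), mesitylene (1.1 equiv), TfOH (2 equiv), CH2Cl2, 0 → 23 °C; Et2O precipitation
Reagents that add atoms: mesitylene Cc1cc(C)cc(C)c1; trifluoromethanesulfonic acid OS(=O)(=O)C(F)(F)F
Why: One-pot oxidation of the aryl iodide to trivalent iodine and electrophilic aromatic substitution on mesitylene (Olofsson-type diaryliodonium synthesis), mesityl being the bulky group that is not transferred later.

Step 3
Reactants: 4 [3-(acetyloxy)-5-(acetyloxymethyl)phenyl](2,4,6-trimethylphenyl)iodonium trifluoromethanesulfonate; 5 (S)-citronellal [(3S)-3,7-dimethyloct-6-enal]; 6 1-(triphenylphosphoranylidene)propan-2-one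
Product: 8 (3E,5R,6S)-5-[3-(acetyloxy)-5-(acetyloxymethyl)phenyl]-6,10-dimethylundeca-3,9-dien-2-one, via aryl aldehyde 7 (not isolated)
Conditions: CuBr (10 mol %), (2R,5R)-5-benzyl-2-tert-butyl-3-methylimidazolidin-4-one·Cl3CCO2H (10 mol %), NaHCO3, PhMe–Et2O 2:1, 23 °C; then 6 (1.5 equiv), CH2Cl2, 23 °C
Reagents that add atoms: none
Why: Organocatalytic enantioselective α-arylation of an aldehyde (chiral enamine plus the aryl–copper species from the diaryliodonium salt) transfers the unhindered aryl to the enamine face left open by the catalyst, the antipode that gives (S)-2-arylalkanals, and so sets C4 as S under catalyst control (C11 comes unchanged from 5), and the epimerisable aldehyde is trapped at once by E-selective Wittig olefination with the stabilised ylide.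

Step 4
Reactants: 8 (3E,5R,6S)-5-[3-(acetyloxy)-5-(acetyloxymethyl)phenyl]-6,10-dimethylundeca-3,9-dien-2-one
Product: 10 (5S,6S)-5-[3-hydroxy-5-(hydroxymethyl)phenyl]-6,10-dimethylundec-9-en-2-one, via diacetate ketone 9 (not isolated)
Conditions: Cu(OAc)2·H2O (3 mol %), 1,2-(Ph2P)2C6H4 (3 mol %), (EtO)2MeSiH (1.5 equiv), t-BuOH (1.5 equiv), PhMe, 23 °C; then K2CO3 (0.3 equiv), MeOH, 23 °C
Reagents that add atoms: none
Why: Copper hydride 1,4-reduction of the enone (the isolated trisubstituted alkene is untouched and C4 is not epimerised because no base acts on the enone) followed by carbonate-catalysed transesterification that frees the phenol and the benzylic alcohol; no new stereocentre.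

Step 5
Reactants: 10 (5S,6S)-5-[3-hydroxy-5-(hydroxymethyl)phenyl]-6,10-dimethylundec-9-en-2-one
Product: 12 [(8S)-4-(acetyloxy)-5-methyl-8-[(2S)-6-methylhept-5-en-2-yl]-7,8-dihydronaphthalen-2-yl]methyl acetate, via dihydronaphthalene diol 11 (not isolated)
Conditions: SnCl4 (15 mol %), Bu3N (40 mol %), PhMe, 80 °C (−H2O); then Ac2O, pyridine, DMAP (cat.), 23 °C
Reagents that add atoms: acetic anhydride CC(=O)OC(C)=O
Why: Phenoxide-templated ortho-specific hydroxyalkylation (Casiraghi-type tin phenoxide, in which the carbonyl bound to tin on O8 can reach only C8a and not the position para to oxygen) followed by dehydration of the tertiary o-hydroxybenzylic alcohol (Bradsher-type cyclodehydration) closes ring B and gives the C1=C2 alkene, and the crude diol is acetylated; C4 and C11 are untouched.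

Step 6
Reactants: 12 [(8S)-4-(acetyloxy)-5-methyl-8-[(2S)-6-methylhept-5-en-2-yl]-7,8-dihydronaphthalen-2-yl]methyl acetate
Product: 14 (1S,2S,4S)-6-(hydroxymethyl)-1-methyl-4-[(2S)-6-methylhept-5-en-2-yl]-1,2,3,4-tetrahydronaphthalene-2,8-diol, via pinacol boronate 13 (not isolated)
Conditions: [Rh(nbd)2]BF4 (2 mol %), TADDOL phenyl phosphite (4 mol %), pinacolborane (2 equiv), THF, 40 °C; then NaOH, H2O2, H2O, 0 → 23 °C
Reagents that add atoms: pinacolborane CC1(C)OBOC1(C)C (boron of 13); hydrogen peroxide OO (C2 oxygen of 14)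
Why: Proposed new method: acetate-directed rhodium-catalysed asymmetric hydroboration of a 1,1,2-trisubstituted cyclic styrene, in which the C8 acetate carbonyl and the neighbouring C1=C2 alkene bind the cationic rhodium–phosphite as a two-point chelate, H–Bpin adds syn with boron at the less hindered non-benzylic C2 and hydrogen at C1 so that one face selection fixes both centres with methyl trans to boron, the ligand antipode is the one that places rhodium on the face syn to the C4 chain (catalyst control against the substrate bias), the remote trisubstituted alkene has no directing group and is inert to this catalyst, and alkaline peroxide then replaces boron by oxygen with retention while hydrolysing both acetates; the closest known reaction type is carbonyl-directed catalytic asymmetric hydroboration of β,γ-unsaturated amides and esters with rhodium, TADDOL phosphites and pinacolborane followed by stereoretentive C–B oxidation.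

Step 7
Reactants: 14 (1S,2S,4S)-6-(hydroxymethyl)-1-methyl-4-[(2S)-6-methylhept-5-en-2-yl]-1,2,3,4-tetrahydronaphthalene-2,8-diol
Product: 15 [(5S,6S,8S)-4,6-bis(acetyloxy)-5-methyl-8-[(2S)-6-methylhept-5-en-2-yl]-5,6,7,8-tetrahydronaphthalen-2-yl]methyl acetate
Conditions: Ac2O (4 equiv), pyridine, DMAP (5 mol %), CH2Cl2, 23 °C
Reagents that add atoms: acetic anhydride CC(=O)OC(C)=O
Why: DMAP-catalysed acetylation (nucleophilic acyl substitution) of all three hydroxyls without touching any stereocentre.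

Step 8
Reactants: 15 [(5S,6S,8S)-4,6-bis(acetyloxy)-5-methyl-8-[(2S)-6-methylhept-5-en-2-yl]-5,6,7,8-tetrahydronaphthalen-2-yl]methyl acetate
Product: 16 [(5S,6S,8S)-6-(acetyloxy)-4-hydroxy-5-methyl-8-[(2S)-6-methylhept-5-en-2-yl]-5,6,7,8-tetrahydronaphthalen-2-yl]methyl acetate
Conditions: pyrrolidine (1.2 equiv), MeCN, 0 → 23 °C
Reagents that add atoms: none
Why: Chemoselective aminolysis of the aryl ester, whose phenoxide leaving group makes it far more reactive towards the secondary amine than the primary and secondary alkyl acetates, frees only the C8 phenol and gives the target.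

**Compound list**
1 | methyl 3-hydroxy-5-iodobenzoate | COC(=O)c1cc(O)cc(I)c1 | starting material
2 | 3-(hydroxymethyl)-5-iodophenol | OCc1cc(O)cc(I)c1 | intermediate
3 | [3-(acetyloxy)-5-iodophenyl]methyl acetate | CC(=O)OCc1cc(OC(C)=O)cc(I)c1 | intermediate
4 | [3-(acetyloxy)-5-(acetyloxymethyl)phenyl](2,4,6-trimethylphenyl)iodonium trifluoromethanesulfonate | CC(=O)OCc1cc(OC(C)=O)cc(c1)[I+]c1c(C)cc(C)cc1C.[O-]S(=O)(=O)C(F)(F)F | intermediate
5 | (S)-citronellal, (3S)-3,7-dimethyloct-6-enal | O=CC[C@@H](C)CCC=C(C)C | starting material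
6 | 1-(triphenylphosphoranylidene)propan-2-one | CC(=O)C=P(c1ccccc1)(c1ccccc1)c1ccccc1 | starting material
7 | (2S,3S)-2-[3-(acetyloxy)-5-(acetyloxymethyl)phenyl]-3,7-dimethyloct-6-enal | CC(=O)OCc1cc(OC(C)=O)cc(c1)[C@H]([C@@H](C)CCC=C(C)C)C=O | intermediate
8 | (3E,5R,6S)-5-[3-(acetyloxy)-5-(acetyloxymethyl)phenyl]-6,10-dimethylundeca-3,9-dien-2-one | CC(=O)OCc1cc(OC(C)=O)cc(c1)[C@H]([C@@H](C)CCC=C(C)C)/C=C/C(C)=O | intermediate
9 | (5S,6S)-5-[3-(acetyloxy)-5-(acetyloxymethyl)phenyl]-6,10-dimethylundec-9-en-2-one | CC(=O)OCc1cc(OC(C)=O)cc(c1)[C@H]([C@@H](C)CCC=C(C)C)CCC(C)=O | intermediate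
10 | (5S,6S)-5-[3-hydroxy-5-(hydroxymethyl)phenyl]-6,10-dimethylundec-9-en-2-one | OCc1cc(O)cc(c1)[C@H]([C@@H](C)CCC=C(C)C)CCC(C)=O | intermediate
11 | (5S)-3-(hydroxymethyl)-8-methyl-5-[(2S)-6-methylhept-5-en-2-yl]-5,6-dihydronaphthalen-1-ol | OCc1cc(O)c2c(c1)[C@H]([C@@H](C)CCC=C(C)C)CC=C2C | intermediate
12 | [(8S)-4-(acetyloxy)-5-methyl-8-[(2S)-6-methylhept-5-en-2-yl]-7,8-dihydronaphthalen-2-yl]methyl acetate | CC(=O)OCc1cc(OC(C)=O)c2c(c1)[C@H]([C@@H](C)CCC=C(C)C)CC=C2C | intermediate
13 | [(5R,6S,8S)-4-(acetyloxy)-5-methyl-8-[(2S)-6-methylhept-5-en-2-yl]-6-(4,4,5,5-tetramethyl-1,3,2-dioxaborolan-2-yl)-5,6,7,8-tetrahydronaphthalen-2-yl]methyl acetate | CC(=O)OCc1cc(OC(C)=O)c2c(c1)[C@H]([C@@H](C)CCC=C(C)C)C[C@H](B3OC(C)(C)C(C)(C)O3)[C@H]2C | intermediate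
14 | (1S,2S,4S)-6-(hydroxymethyl)-1-methyl-4-[(2S)-6-methylhept-5-en-2-yl]-1,2,3,4-tetrahydronaphthalene-2,8-diol | OCc1cc(O)c2c(c1)[C@H]([C@@H](C)CCC=C(C)C)C[C@H](O)[C@H]2C | intermediate
15 | [(5S,6S,8S)-4,6-bis(acetyloxy)-5-methyl-8-[(2S)-6-methylhept-5-en-2-yl]-5,6,7,8-tetrahydronaphthalen-2-yl]methyl acetate | CC(=O)OCc1cc(OC(C)=O)c2c(c1)[C@H]([C@@H](C)CCC=C(C)C)C[C@H](OC(C)=O)[C@H]2C | intermediate
16 | [(5S,6S,8S)-6-(acetyloxy)-4-hydroxy-5-methyl-8-[(2S)-6-methylhept-5-en-2-yl]-5,6,7,8-tetrahydronaphthalen-2-yl]methyl acetate | CC(=O)OCc1cc(O)c2c(c1)[C@H]([C@@H](C)CCC=C(C)C)C[C@H](OC(C)=O)[C@H]2C | target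

**Count and risks**
Total steps: 8. Longest linear sequence: 8 steps (1 → 3 → 4 → 8 → 10 → 12 → 14 → 15 → 16; citronellal 5 enters at step 3).

Most likely to fail, step 6 (the new directed hydroboration). The hindered trisubstituted alkene may not insert, or attack anti to the pseudoaxial C4 chain may override the ligand and give the wrong C1/C2 pair. The fallback uses known chemistry, sets out from enone 8 and comes back at triol 14. Cu(OAc)2/bisphosphine-catalysed 1,4-hydrosilylation with Et3SiH gives the triethylsilyl enol ether F1. Rubottom oxidation (mCPBA, NaHCO3, CH2Cl2, −20 °C, the enol ether reacting before the side-chain alkene) gives the α-hydroxy ketone F2. K2CO3 in MeOH frees both hydroxyls to give the keto triol F3. The tin-templated closure of step 5 then closes ring B with loss of water through the enol and gives the 2-tetralone F4, whose C1 is equilibrated with DBU to the epimer with methyl trans to the C4 chain. Reduction with (R)-Me-CBS and catecholborane sets C2 by reagent control and gives 14.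

Second, step 5 (regiochemistry of ring closure). Closure para instead of ortho to the phenol would give the 6-hydroxy regioisomer. The fallback sets out from aldehyde 7 and comes back at 11. Horner–Wadsworth–Emmons reaction with diethyl (cyanomethyl)phosphonate (LiCl, DBU) gives the unsaturated nitrile F5. Copper hydride 1,4-reduction gives the saturated nitrile F6, and pyrrolidine removes the phenolic acetate to give the phenol nitrile F7. BCl3/AlCl3 (boron-bridged, ortho-specific Sugasawa-type acylation by the nitrile, then aqueous HCl) can close only at C8a and gives the hydroxy tetralone F8. Excess MeMgBr, which also cleaves the remaining acetate, gives the tertiary alcohol F9, and TsOH-catalysed dehydration gives 11.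

Third, step 3 (α-arylation of a β-branched aldehyde). The enamine may form slowly or the diastereocontrol at C4 may erode. The fallback sets out from iodide 3 and aldehyde 5 and comes back at 8. Pd(OAc)2/rac-BINAP-catalysed α-arylation of 5 with 3 (Cs2CO3, dioxane, 80 °C) gives 7 together with the epimeric aldehyde F10, without the chiral amine or the iodonium salt. Wittig reaction with 6 then gives 8 and the epimeric enone F11, which are separated by chromatography.

Further compounds
F1 | step 6 | (5S,6S)-5-[3-(acetyloxy)-5-(acetyloxymethyl)phenyl]-6,10-dimethyl-2-(triethylsilyloxy)undeca-2,9-diene | CC(=O)OCc1cc(OC(C)=O)cc(c1)[C@H]([C@@H](C)CCC=C(C)C)CC=C(C)O[Si](CC)(CC)CC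
F2 | step 6 | (5S,6S)-5-[3-(acetyloxy)-5-(acetyloxymethyl)phenyl]-3-hydroxy-6,10-dimethylundec-9-en-2-one (C3 epimers) | CC(=O)OCc1cc(OC(C)=O)cc(c1)[C@H]([C@@H](C)CCC=C(C)C)CC(O)C(C)=O
F3 | step 6 | (5S,6S)-3-hydroxy-5-[3-hydroxy-5-(hydroxymethyl)phenyl]-6,10-dimethylundec-9-en-2-one (C3 epimers) | OCc1cc(O)cc(c1)[C@H]([C@@H](C)CCC=C(C)C)CC(O)C(C)=O
F4 | step 6 | (1S,4S)-8-hydroxy-6-(hydroxymethyl)-1-methyl-4-[(2S)-6-methylhept-5-en-2-yl]-3,4-dihydronaphthalen-2(1H)-one | OCc1cc(O)c2c(c1)[C@H]([C@@H](C)CCC=C(C)C)CC(=O)[C@H]2C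
F5 | step 5 | (2E,4R,5S)-4-[3-(acetyloxy)-5-(acetyloxymethyl)phenyl]-5,9-dimethyldeca-2,8-dienenitrile | CC(=O)OCc1cc(OC(C)=O)cc(c1)[C@H]([C@@H](C)CCC=C(C)C)/C=C/C#N
F6 | step 5 | (4S,5S)-4-[3-(acetyloxy)-5-(acetyloxymethyl)phenyl]-5,9-dimethyldec-8-enenitrile | CC(=O)OCc1cc(OC(C)=O)cc(c1)[C@H]([C@@H](C)CCC=C(C)C)CCC#N
F7 | step 5 | (4S,5S)-4-[3-(acetyloxymethyl)-5-hydroxyphenyl]-5,9-dimethyldec-8-enenitrile | CC(=O)OCc1cc(O)cc(c1)[C@H]([C@@H](C)CCC=C(C)C)CCC#N
F8 | step 5 | [(8S)-4-hydroxy-8-[(2S)-6-methylhept-5-en-2-yl]-5-oxo-5,6,7,8-tetrahydronaphthalen-2-yl]methyl acetate | CC(=O)OCc1cc(O)c2c(c1)[C@H]([C@@H](C)CCC=C(C)C)CCC2=O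
F9 | step 5 | (4S)-6-(hydroxymethyl)-1-methyl-4-[(2S)-6-methylhept-5-en-2-yl]-1,2,3,4-tetrahydronaphthalene-1,8-diol (C1 epimers) | OCc1cc(O)c2c(c1)[C@H]([C@@H](C)CCC=C(C)C)CCC2(C)O
F10 | step 3 | (2R,3S)-2-[3-(acetyloxy)-5-(acetyloxymethyl)phenyl]-3,7-dimethyloct-6-enal | CC(=O)OCc1cc(OC(C)=O)cc(c1)[C@@H]([C@@H](C)CCC=C(C)C)C=O
F11 | step 3 | (3E,5S,6S)-5-[3-(acetyloxy)-5-(acetyloxymethyl)phenyl]-6,10-dimethylundeca-3,9-dien-2-one | CC(=O)OCc1cc(OC(C)=O)cc(c1)[C@@H]([C@@H](C)CCC=C(C)C)/C=C/C(C)=O
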